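**Retrosynthetic overview**

1. Guaiane locants are used in the discussion and systematic locants in the compound names. The seven-membered ring (C1, C5–C10) hides two pieces: C9–C8(O)–C7–C11 is a masked acetoacetate (three ring carbons) and C6–C5(O)–C1–C10–C14 is a masked 2-oxy-penta-1,3-diene (four ring carbons).
2. Seven-membered ring first: a rhodium siloxyvinyl carbenoid cyclopropanates the C5=C6 alkene and a Cope shift forms C6–C7 and C9–C10 and sets C10.
3. Five-membered ring second: the regiodefined C5 enol ether takes up C2–C3–C4–C15 at C1 as a 2-oxobutyl group (nitroalkene Michael addition, Nef hydrolysis), and aldol condensation closes C4=C5.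
4. C7 and C8 come from dynamic kinetic hydrogenation of the β-keto ester (trans) followed by Mitsunobu inversion at C8. The ester becomes the C11 carbinol with MeMgBr while the enone is masked as its allylic alcohol.
5. Endgame: methacryloylation of the C8 hydroxyl, then acetylation of the C11 hydroxyl.

Key step: step 4

Assumption: the senses of induction of Rh2(R-PTAD)4 (step 4) and of the (S)-BINAP ruthenium catalyst (step 8) are assigned by analogy with closely related substrates; should either prove opposite, the enantiomeric ligand is used and nothing else changes.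

**Route**

Step 1
Reactants: 1 methyl 3-oxobutanoate (methyl acetoacetate)
Product: 2 methyl 2-diazo-3-oxobutanoate
Conditions: p-ABSA, Et3N, MeCN, 0 °C → rt
Reagents that add atoms: 4-acetamidobenzenesulfonyl azide (p-ABSA), CC(=O)Nc1ccc(cc1)S(=O)(=O)N=[N+]=[N-]
Why: Regitz diazo transfer, in which the triethylammonium enolate of the β-keto ester attacks the terminal nitrogen of the sulfonyl azide and the adduct collapses to the diazo compound and the sulfonamide.

Step 2
Reactants: 2 methyl 2-diazo-3-oxobutanoate
Product: 3 methyl 3-(tert-butyldimethylsilyloxy)-2-diazobut-3-enoate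
Conditions: TBSOTf, Et3N, CH2Cl2, 0 °C
Reagents that add atoms: tert-butyldimethylsilyl trifluoromethanesulfonate (TBSOTf), CC(C)(C)[Si](C)(C)OS(=O)(=O)C(F)(F)F
Why: Soft enolisation, in which the silyl triflate activates the ketone and triethylamine removes a proton from the only enolisable position (the acetyl methyl), so that O-silylation gives the siloxyvinyl diazoacetate with the diazo group intact.

Step 3
Reactants: 4 (E)-pent-3-en-2-one
Product: 5 (E)-2-(triethylsilyloxy)penta-1,3-diene
Conditions: Et3SiOTf, Et3N, Et2O, 0 °C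
Reagents that add atoms: triethylsilyl trifluoromethanesulfonate (Et3SiOTf), CC[Si](CC)(CC)OS(=O)(=O)C(F)(F)F
Why: Soft enolisation of the enone with silyl triflate and amine removes an α′-methyl proton and gives the cross-conjugated 2-siloxy diene, the E-alkene being carried through unchanged.

Step 4
Reactants: 3 methyl 3-(tert-butyldimethylsilyloxy)-2-diazobut-3-enoate; 5 (E)-2-(triethylsilyloxy)penta-1,3-diene
Product: 7 methyl (S)-2-(tert-butyldimethylsilyloxy)-4-methyl-6-(triethylsilyloxy)cyclohepta-1,5-diene-1-carboxylate, via cis-divinylcyclopropane 6 (not isolated)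
Conditions: Rh2(R-PTAD)4 (1 mol%), 5 (3 equiv), hexanes, −26 °C, slow addition of 3; then 23 °C
Reagents that add atoms: none
Why: Rh2(R-PTAD)4 extrudes N2 from 3 to give a donor–acceptor siloxyvinyl carbenoid at C7, which adds in an asynchronous concerted way to the electron-rich, unhindered C5=C6 enol-ether alkene of 5 (C6–C7 bond leading), the trans-disubstituted C1=C10 alkene being inert to such carbenoids and the siloxy group on the carbenoid suppressing vinylogous attack. The closest known reaction type is the dirhodium-carboxylate-catalysed tandem cyclopropanation–Cope rearrangement, the (4+3) cycloaddition of siloxyvinyl diazoacetates with dienes, which tolerates oxygenated dienes. The three-membered ring of 6 closes by (2+1) carbene transfer with the propenyl group cis to the siloxyvinyl donor; the seven-membered ring then closes not end to end but by a [3,3] sigmatropic shift through a boat transition state that breaks C5–C7 and forms C9–C10. C10 is the only stereocentre of 7: the chiral carboxylate ligands fix the (1R,2S) configuration of the cyclopropane, and the boat geometry with the E-methyl on the outside relays it to (S)-C10. The step needs site selectivity for the siloxy-bearing terminal alkene, a cis-divinyl relationship and one enantioface; the first is secured by the electronic and steric bias of the diene, the second by the preference of donor–acceptor carbenoids to place the alkene π-substituent next to the donor, and the third by the catalyst, with a hydrocarbon solvent at low temperature disfavouring zwitterionic opening of the push–pull cyclopropane.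

Step 5
Reactants: 8 2-nitrobutan-1-ol
Product: 9 2-nitrobut-1-ene
Conditions: phthalic anhydride, 180 °C, reduced pressure, distillation
Reagents that add atoms: none
Why: Dehydration of a β-nitro alcohol, in which phthalic anhydride acylates the primary hydroxyl and the half-ester eliminates by an E1cB pathway through the nitronate, the volatile nitroalkene being distilled out as it forms.

Step 6
Reactants: 7 methyl (S)-2-(tert-butyldimethylsilyloxy)-4-methyl-6-(triethylsilyloxy)cyclohepta-1,5-diene-1-carboxylate; 9 2-nitrobut-1-ene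
Product: 11 methyl (4S,5R)-4-methyl-2,6-dioxo-5-(2-oxobutyl)cycloheptane-1-carboxylate, via silyl nitronate 10 (not isolated)
Conditions: 9 (1.5 equiv), SnCl4 (1.1 equiv), CH2Cl2, −78 °C; H2O, 40 °C; then 1 M HCl, THF, rt
Reagents that add atoms: water, O
Why: Mukaiyama–Michael addition followed by Nef hydrolysis (the nitroalkene route to 1,4-diketones), in which the C5=C1 triethylsilyl enol ether, far more nucleophilic than the ester-conjugated C7=C8 enol ether, attacks the SnCl4-activated nitroalkene through C1 on the exo face of the ring, anti to the C10–C9 bond with the C10 methyl pseudo-equatorial, which sets C1 (R) with the new chain trans to the methyl, and aqueous acid then turns the nitronate into the C3 ketone and frees the C7/C8 β-keto ester; a fluoride-triggered alkylation is avoided because it would unmask the more stabilised C7 enolate first.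

Step 7
Reactants: 11 methyl (4S,5R)-4-methyl-2,6-dioxo-5-(2-oxobutyl)cycloheptane-1-carboxylate
Product: 12 methyl (8S,8aR)-3,8-dimethyl-2,6-dioxo-1,2,4,5,6,7,8,8a-octahydroazulene-5-carboxylate
Conditions: NaOMe (3 equiv), MeOH, 0 → 45 °C; AcOH quench
Reagents that add atoms: none
Why: Intramolecular aldol condensation of the C3/C5 1,4-diketone, in which the C4 enolate closes the five-membered ring onto the C5 ketone and dehydration gives the tetrasubstituted C4=C5 enone, while the β-keto ester rests as its sodium enolate and is thereby shielded from retro-Claisen cleavage, the alternative aldol modes are bridged and reversible, and C1 can settle in the more stable arrangement trans to the C10 methyl.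

Step 8
Reactants: 12 methyl (8S,8aR)-3,8-dimethyl-2,6-dioxo-1,2,4,5,6,7,8,8a-octahydroazulene-5-carboxylate
Product: 13 methyl (5S,6S,8S,8aR)-6-hydroxy-3,8-dimethyl-2-oxo-1,2,4,5,6,7,8,8a-octahydroazulene-5-carboxylate
Conditions: [RuCl(C6H6)((S)-BINAP)]Cl (1 mol%), H2 (100 atm), CH2Cl2, 50 °C
Reagents that add atoms: none
Why: Noyori asymmetric hydrogenation with dynamic kinetic resolution, in which C7 epimerises rapidly through the enol, the (S)-BINAP ruthenium catalyst reduces the chelated keto ester under reagent control to set C8 (S), the anti preference of 2-alkoxycarbonyl cycloalkanones places the ester trans to the hydroxyl and so sets C7 (S), and the non-chelating tetrasubstituted enone is left alone.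

Step 9
Reactants: 13 methyl (5S,6S,8S,8aR)-6-hydroxy-3,8-dimethyl-2-oxo-1,2,4,5,6,7,8,8a-octahydroazulene-5-carboxylate
Product: 14 methyl (5S,6R,8S,8aR)-6-(benzoyloxy)-3,8-dimethyl-2-oxo-1,2,4,5,6,7,8,8a-octahydroazulene-5-carboxylate
Conditions: PhCO2H, PPh3, DIAD, toluene, 0 °C → rt
Reagents that add atoms: benzoic acid, OC(=O)c1ccccc1
Why: Mitsunobu reaction, in which benzoate displaces the C8 oxyphosphonium group by SN2 with inversion, turning C8 from S to R and placing the oxygen cis to the C7 ester, and because H7 is syn to the leaving group no anti elimination to the conjugated ester is available.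

Step 10
Reactants: 14 methyl (5S,6R,8S,8aR)-6-(benzoyloxy)-3,8-dimethyl-2-oxo-1,2,4,5,6,7,8,8a-octahydroazulene-5-carboxylate
Product: 15 methyl (5S,6R,8S,8aR)-6-(benzoyloxy)-2-hydroxy-3,8-dimethyl-1,2,4,5,6,7,8,8a-octahydroazulene-5-carboxylate
Conditions: NaBH4, CeCl3·7H2O, MeOH, −40 → 0 °C
Reagents that add atoms: none
Why: Luche reduction, in which the cerium-assisted borohydride reduces the enone carbonyl in 1,2 fashion and leaves both esters, so that C3 is masked as an allylic alcohol (configuration immaterial) before the organometallic step.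

Step 11
Reactants: 15 methyl (5S,6R,8S,8aR)-6-(benzoyloxy)-2-hydroxy-3,8-dimethyl-1,2,4,5,6,7,8,8a-octahydroazulene-5-carboxylate
Product: 16 (5S,6R,8S,8aR)-5-(2-hydroxypropan-2-yl)-3,8-dimethyl-1,2,4,5,6,7,8,8a-octahydroazulene-2,6-diol
Conditions: MeMgBr (8 equiv), THF, −20 °C → rt; aq. NH4Cl
Reagents that add atoms: methylmagnesium bromide, C[Mg]Br
Why: Grignard addition, in which two methyl groups add to the C7 methyl ester to give the C11 tertiary carbinol and the same reagent cleaves the benzoate as 2-phenylpropan-2-ol, no ketone being present and the stereocentres at C7 and C8 being untouched.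

Step 12
Reactants: 16 (5S,6R,8S,8aR)-5-(2-hydroxypropan-2-yl)-3,8-dimethyl-1,2,4,5,6,7,8,8a-octahydroazulene-2,6-diol
Product: 17 (5S,6R,8S,8aR)-6-hydroxy-5-(2-hydroxypropan-2-yl)-3,8-dimethyl-4,5,6,7,8,8a-hexahydroazulen-2(1H)-one
Conditions: MnO2 (activated, excess), CH2Cl2, rt
Reagents that add atoms: none
Why: Chemoselective allylic oxidation, in which MnO2 oxidises only the allylic C3 alcohol (both epimers) back to the enone and leaves the saturated secondary C8 and tertiary C11 hydroxyls.

Step 13
Reactants: 17 (5S,6R,8S,8aR)-6-hydroxy-5-(2-hydroxypropan-2-yl)-3,8-dimethyl-4,5,6,7,8,8a-hexahydroazulen-2(1H)-one; 18 methacrylic anhydride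
Product: 19 (5S,6R,8S,8aR)-5-(2-hydroxypropan-2-yl)-3,8-dimethyl-2-oxo-1,2,4,5,6,7,8,8a-octahydroazulen-6-yl 2-methylprop-2-enoate
Conditions: 18 (1.3 equiv), Et3N, DMAP (cat.), CH2Cl2, 0 °C → rt
Reagents that add atoms: none
Why: DMAP-catalysed acylation, in which the acylpyridinium from the anhydride esterifies the secondary C8 hydroxyl with retention while the tertiary C11 hydroxyl is too hindered to react at room temperature.

Step 14
Reactants: 19 (5S,6R,8S,8aR)-5-(2-hydroxypropan-2-yl)-3,8-dimethyl-2-oxo-1,2,4,5,6,7,8,8a-octahydroazulen-6-yl 2-methylprop-2-enoate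
Product: 20 (5S,6R,8S,8aR)-5-(2-acetoxypropan-2-yl)-3,8-dimethyl-2-oxo-1,2,4,5,6,7,8,8a-octahydroazulen-6-yl 2-methylprop-2-enoate
Conditions: Ac2O (excess), DMAP (1 equiv), Et3N, CH2Cl2, 40 °C
Reagents that add atoms: acetic anhydride, CC(=O)OC(C)=O
Why: DMAP-promoted acetylation of the tertiary alcohol with excess anhydride under mild heating, conditions under which the methacrylate, the enone and the four stereocentres should be stable.

**Compound list**

1 | methyl 3-oxobutanoate (methyl acetoacetate) | COC(=O)CC(C)=O | starting material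
2 | methyl 2-diazo-3-oxobutanoate | COC(=O)C(=[N+]=[N-])C(C)=O | intermediate
3 | methyl 3-(tert-butyldimethylsilyloxy)-2-diazobut-3-enoate | COC(=O)C(=[N+]=[N-])C(=C)O[Si](C)(C)C(C)(C)C | intermediate
4 | (E)-pent-3-en-2-one | C/C=C/C(C)=O | starting material
5 | (E)-2-(triethylsilyloxy)penta-1,3-diene | C=C(O[Si](CC)(CC)CC)/C=C/C | intermediate
6 | methyl (1R,2S)-1-[1-(tert-butyldimethylsilyloxy)ethenyl]-2-[(E)-prop-1-en-1-yl]-2-(triethylsilyloxy)cyclopropane-1-carboxylate, the two alkenyl groups cis (not isolated) | COC(=O)[C@@]1(C(=C)O[Si](C)(C)C(C)(C)C)C[C@]1(O[Si](CC)(CC)CC)/C=C/C | intermediate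
7 | methyl (S)-2-(tert-butyldimethylsilyloxy)-4-methyl-6-(triethylsilyloxy)cyclohepta-1,5-diene-1-carboxylate | COC(=O)C1=C(O[Si](C)(C)C(C)(C)C)C[C@H](C)C=C(O[Si](CC)(CC)CC)C1 | intermediate
8 | 2-nitrobutan-1-ol (racemic) | CCC(CO)[N+](=O)[O-] | starting material
9 | 2-nitrobut-1-ene | C=C(CC)[N+](=O)[O-] | intermediate
10 | triethylsilyl nitronate of methyl (4S,5R)-2-(tert-butyldimethylsilyloxy)-4-methyl-5-(2-nitrobutyl)-6-oxocyclohept-1-ene-1-carboxylate (not isolated) | COC(=O)C1=C(O[Si](C)(C)C(C)(C)C)C[C@H](C)[C@@H](CC(CC)=[N+]([O-])O[Si](CC)(CC)CC)C(=O)C1 | intermediate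
11 | methyl (4S,5R)-4-methyl-2,6-dioxo-5-(2-oxobutyl)cycloheptane-1-carboxylate (C1 of the ring labile: epimers and enol) | O=C1C[C@H](C)[C@@H](CC(=O)CC)C(=O)CC1C(=O)OC | intermediate
12 | methyl (8S,8aR)-3,8-dimethyl-2,6-dioxo-1,2,4,5,6,7,8,8a-octahydroazulene-5-carboxylate (C5 labile: epimers and enol) | O=C1C[C@H](C)[C@H]2CC(=O)C(C)=C2CC1C(=O)OC | intermediate
13 | methyl (5S,6S,8S,8aR)-6-hydroxy-3,8-dimethyl-2-oxo-1,2,4,5,6,7,8,8a-octahydroazulene-5-carboxylate (hydroxyl trans to ester) | O[C@H]1C[C@H](C)[C@H]2CC(=O)C(C)=C2C[C@@H]1C(=O)OC | intermediate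
14 | methyl (5S,6R,8S,8aR)-6-(benzoyloxy)-3,8-dimethyl-2-oxo-1,2,4,5,6,7,8,8a-octahydroazulene-5-carboxylate (benzoate cis to ester) | O=C(O[C@@H]1C[C@H](C)[C@H]2CC(=O)C(C)=C2C[C@@H]1C(=O)OC)c1ccccc1 | intermediate
15 | methyl (5S,6R,8S,8aR)-6-(benzoyloxy)-2-hydroxy-3,8-dimethyl-1,2,4,5,6,7,8,8a-octahydroazulene-5-carboxylate (both C2 epimers) | O=C(O[C@@H]1C[C@H](C)[C@H]2CC(O)C(C)=C2C[C@@H]1C(=O)OC)c1ccccc1 | intermediate
16 | (5S,6R,8S,8aR)-5-(2-hydroxypropan-2-yl)-3,8-dimethyl-1,2,4,5,6,7,8,8a-octahydroazulene-2,6-diol (both C2 epimers) | O[C@@H]1C[C@H](C)[C@H]2CC(O)C(C)=C2C[C@@H]1C(C)(C)O | intermediate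
17 | (5S,6R,8S,8aR)-6-hydroxy-5-(2-hydroxypropan-2-yl)-3,8-dimethyl-4,5,6,7,8,8a-hexahydroazulen-2(1H)-one | O[C@@H]1C[C@H](C)[C@H]2CC(=O)C(C)=C2C[C@@H]1C(C)(C)O | intermediate
18 | methacrylic anhydride (2-methylprop-2-enoic anhydride) | C=C(C)C(=O)OC(=O)C(C)=C | starting material
19 | (5S,6R,8S,8aR)-5-(2-hydroxypropan-2-yl)-3,8-dimethyl-2-oxo-1,2,4,5,6,7,8,8a-octahydroazulen-6-yl 2-methylprop-2-enoate | C=C(C)C(=O)O[C@@H]1C[C@H](C)[C@H]2CC(=O)C(C)=C2C[C@@H]1C(C)(C)O | intermediate
20 | (5S,6R,8S,8aR)-5-(2-acetoxypropan-2-yl)-3,8-dimethyl-2-oxo-1,2,4,5,6,7,8,8a-octahydroazulen-6-yl 2-methylprop-2-enoate (CNP0318307.1) | C=C(C)C(=O)O[C@@H]1C[C@H](C)[C@H]2CC(=O)C(C)=C2C[C@@H]1C(C)(C)OC(C)=O | target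

**Step count**

Total: 14 steps. Longest linear sequence: 12 steps (1 → 2 → 3 → 7 → 11 → 12 → 13 → 14 → 15 → 16 → 17 → 19 → 20).

**Steps most likely to fail**

Step 4. The process at risk is enantioface discrimination on the unusual 1,1-disubstituted siloxy alkene, together with loss of enantiopurity if the vicinal siloxy/ester cyclopropane opens heterolytically and recloses before the Cope shift. The fallback sets out from 3 and 5 and comes back at 13; it takes the absolute configuration from the hydrogenation instead of the cycloaddition. Achiral Rh2(OPiv)4 in hexanes should give 7 together with its enantiomer, methyl (R)-2-(tert-butyldimethylsilyloxy)-4-methyl-6-(triethylsilyloxy)cyclohepta-1,5-diene-1-carboxylate F2, through 6 and the mirror-image (1S,2R)-cyclopropane F1. The racemate is taken through steps 6 and 7 unchanged. The antipodal series runs through the (4R,5S)-silyl nitronate F3, methyl (4R,5S)-4-methyl-2,6-dioxo-5-(2-oxobutyl)cycloheptane-1-carboxylate F4 and methyl (8R,8aS)-3,8-dimethyl-2,6-dioxo-1,2,4,5,6,7,8,8a-octahydroazulene-5-carboxylate F5. In step 8 the (S)-BINAP catalyst should impose the (5S,6S) configuration (guaiane C7 and C8) on both enantiomers, so that 12 gives 13 and F5 gives the diastereomer methyl (5S,6S,8R,8aS)-6-hydroxy-3,8-dimethyl-2-oxo-1,2,4,5,6,7,8,8a-octahydroazulene-5-carboxylate F6. Chromatography removes F6 and the route continues from 13 with at most half of the material.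

Step 6. The processes at risk are protodesilylation of the C5 enol ether by adventitious acid before C–C bond formation, competing attack through C7 of the push–pull enol ether, and polymerisation of the nitroalkene under SnCl4. The fallback sets out from 7 and comes back at 11; it changes from the polar Lewis-acid manifold to radical alkylation. Compound 7 is irradiated with blue LEDs in MeCN at rt with 1-bromobutan-2-one, fac-Ir(ppy)3 (1 mol%) and 2,6-lutidine. The electrophilic 2-oxobutyl radical should add to C1 of the more electron-rich C5=C1 enol ether, and oxidation of the α-siloxy radical with loss of the triethylsilyl group should give methyl (4S,5R)-2-(tert-butyldimethylsilyloxy)-4-methyl-6-oxo-5-(2-oxobutyl)cyclohept-1-ene-1-carboxylate F7. Treatment with 1 M HCl in THF then removes the remaining silyl group and gives 11.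

Step 9. The processes at risk are E2 loss of the activated C8 oxygen toward C9 and slow SN2 entry of benzoate on the β-face, cis to the C7 ester and the C10 methyl. The fallback sets out from 13 and comes back at 17; it sets C8 by hydride delivery instead of displacement. Luche reduction of 13 should give methyl (5S,6S,8S,8aR)-2,6-dihydroxy-3,8-dimethyl-1,2,4,5,6,7,8,8a-octahydroazulene-5-carboxylate F8. Excess MeMgBr should then give (5S,6S,8S,8aR)-5-(2-hydroxypropan-2-yl)-3,8-dimethyl-1,2,4,5,6,7,8,8a-octahydroazulene-2,6-diol F9. Dess–Martin periodinane (buffered with NaHCO3) should oxidise both secondary hydroxyls to (5R,8S,8aR)-5-(2-hydroxypropan-2-yl)-3,8-dimethyl-4,5,8,8a-tetrahydroazulene-2,6(1H,7H)-dione F10, which is used at once because C7 is now epimerisable. NaBH4 in MeOH/CH2Cl2 at −78 °C reduces a saturated ketone faster than a conjugated enone; it should attack the C8 ketone from the α-face, opposite the C7 2-hydroxypropan-2-yl group and the C10 methyl, and give the cis diol 17.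

**Further compounds**

F1 | step 4 | methyl (1S,2R)-1-[1-(tert-butyldimethylsilyloxy)ethenyl]-2-[(E)-prop-1-en-1-yl]-2-(triethylsilyloxy)cyclopropane-1-carboxylate (enantiomer of 6, not isolated) | COC(=O)[C@]1(C(=C)O[Si](C)(C)C(C)(C)C)C[C@@]1(O[Si](CC)(CC)CC)/C=C/C
F2 | step 4 | methyl (R)-2-(tert-butyldimethylsilyloxy)-4-methyl-6-(triethylsilyloxy)cyclohepta-1,5-diene-1-carboxylate (enantiomer of 7) | COC(=O)C1=C(O[Si](C)(C)C(C)(C)C)C[C@@H](C)C=C(O[Si](CC)(CC)CC)C1
F3 | step 4 | triethylsilyl nitronate of methyl (4R,5S)-2-(tert-butyldimethylsilyloxy)-4-methyl-5-(2-nitrobutyl)-6-oxocyclohept-1-ene-1-carboxylate (enantiomer of 10, not isolated) | COC(=O)C1=C(O[Si](C)(C)C(C)(C)C)C[C@@H](C)[C@H](CC(CC)=[N+]([O-])O[Si](CC)(CC)CC)C(=O)C1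
F4 | step 4 | methyl (4R,5S)-4-methyl-2,6-dioxo-5-(2-oxobutyl)cycloheptane-1-carboxylate (enantiomer of 11) | O=C1C[C@@H](C)[C@H](CC(=O)CC)C(=O)CC1C(=O)OC
F5 | step 4 | methyl (8R,8aS)-3,8-dimethyl-2,6-dioxo-1,2,4,5,6,7,8,8a-octahydroazulene-5-carboxylate (enantiomer of 12) | O=C1C[C@@H](C)[C@@H]2CC(=O)C(C)=C2CC1C(=O)OC
F6 | step 4 | methyl (5S,6S,8R,8aS)-6-hydroxy-3,8-dimethyl-2-oxo-1,2,4,5,6,7,8,8a-octahydroazulene-5-carboxylate | O[C@H]1C[C@@H](C)[C@@H]2CC(=O)C(C)=C2C[C@@H]1C(=O)OC
F7 | step 6 | methyl (4S,5R)-2-(tert-butyldimethylsilyloxy)-4-methyl-6-oxo-5-(2-oxobutyl)cyclohept-1-ene-1-carboxylate | COC(=O)C1=C(O[Si](C)(C)C(C)(C)C)C[C@H](C)[C@@H](CC(=O)CC)C(=O)C1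
F8 | step 9 | methyl (5S,6S,8S,8aR)-2,6-dihydroxy-3,8-dimethyl-1,2,4,5,6,7,8,8a-octahydroazulene-5-carboxylate (both C2 epimers) | O[C@H]1C[C@H](C)[C@H]2CC(O)C(C)=C2C[C@@H]1C(=O)OC
F9 | step 9 | (5S,6S,8S,8aR)-5-(2-hydroxypropan-2-yl)-3,8-dimethyl-1,2,4,5,6,7,8,8a-octahydroazulene-2,6-diol (both C2 epimers) | O[C@H]1C[C@H](C)[C@H]2CC(O)C(C)=C2C[C@@H]1C(C)(C)O
F10 | step 9 | (5R,8S,8aR)-5-(2-hydroxypropan-2-yl)-3,8-dimethyl-4,5,8,8a-tetrahydroazulene-2,6(1H,7H)-dione | O=C1C[C@H](C)[C@H]2CC(=O)C(C)=C2C[C@@H]1C(C)(C)O
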